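**Plan**

Ring numbering used throughout: C1 (CH–OMe), C2 (=CH), C3 (=C–C7H2OBz), C4 (CH–OH), C5 (CH–OBz), C6 (CH–OH). The enabling feature is that C1–C6 form one carbocycle at the oxidation level of a benzene that has taken up two cis-diols, O4/O5 on one face (α) and O6/O1 on the other (β), with C2=C3 left over and the one-carbon branch C7 on C3, where a halogen can stand in.
Retrosynthesis: cut the acyl C–O bonds at O7 and O5 and the O1–CH3 bond, then C3–C7 (alkenyl bromide plus hydroxymethylstannane), then C6–O and C1–O (syn-dihydroxylation), and last C4–O and C5–O, which leaves bromobenzene.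
Forward: no ring is built. The benzene ring is dearomatised by dioxygenation at C4/C5 and the diol is tied as an acetonide. OsO4 then adds O6/O1, O6 is masked as a PMB ether and O1 is methylated. C7 is joined by Stille coupling and O7 benzoylated; the acetonide is removed, O5 benzoylated and O6 released.
Stereochemistry: C4 and C5 come from the enzyme as one enantiomer; C6 and C1 come from OsO4 adding anti to the C4/C5 acetonide; no centre is inverted afterwards.

Key step: step 1

Remark: in step 1 the two reducing equivalents come from NADH, which the living cells recycle at the expense of the glucose feed; the cofactor is therefore treated as catalytic and glucose as the terminal reductant.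

**Route**

Step 1
Reactants: 1 bromobenzene
Product: 2 (1S,2S)-3-bromocyclohexa-3,5-diene-1,2-diol
Conditions: E. coli JM109 (pDTG601) whole cells expressing toluene dioxygenase, IPTG induction, glucose feed, air, pH 7, 30–37 °C; EtOAc extraction
Reagents that add atoms: dioxygen, O=O
Why: Electrons from NADH pass through the reductase and the Rieske [2Fe-2S] ferredoxin to the mononuclear non-heme iron of toluene dioxygenase, which binds O2 side-on and hands both oxygen atoms to the same face of the C4–C5 π bond of the bound arene, so the two C–O bonds form suprafacially and the ring is left as the C1=C6/C2=C3 diene. The closest known reaction type is this very one, the microbial cis-dihydroxylation of monosubstituted benzenes by Rieske dioxygenases of the toluene dioxygenase class, which is established for bromobenzene. No ring is closed; the existing six-membered ring only loses its aromaticity. Both new stereocentres, C4 and C5, are set by the chiral active site, which presents one enantiotopic face of the arene to the iron-bound dioxygen and should deliver the (1S,2S) diol as a single enantiomer. The step needs attack at the ortho/meta bond next to the halogen and not at the ipso/ortho or meta/para bonds, and this is secured by the bromine, which sits in the hydrophobic pocket that normally holds the methyl group of toluene and so places the adjacent C4–C5 bond over the metal. Overoxidation to the catechol is excluded because the recombinant host carries the dioxygenase genes without the cis-diol dehydrogenase.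

Step 2
Reactants: 2 (1S,2S)-3-bromocyclohexa-3,5-diene-1,2-diol
Product: 3 (3aS,7aS)-4-bromo-2,2-dimethyl-3a,7a-dihydro-1,3-benzodioxole
Conditions: Me2C(OMe)2, p-TsOH (cat.), acetone, 0 °C to rt, 30 min; Et3N quench; used at once
Reagents that add atoms: 2,2-dimethoxypropane, COC(C)(C)OC
Why: Acid-catalysed transketalisation (acetonide formation) is fast for the cis-diol, is kept short and quenched with base so that the acid-labile dienediol does not dehydrate to bromophenol, and gives the cis-fused dioxolane that covers the α face for the next step.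

Step 3
Reactants: 3 (3aS,7aS)-4-bromo-2,2-dimethyl-3a,7a-dihydro-1,3-benzodioxole
Product: 4 (3aS,4R,5R,7aS)-7-bromo-2,2-dimethyl-3a,4,5,7a-tetrahydro-1,3-benzodioxole-4,5-diol (O6–H and O1–H on the β face, trans to the acetonide)
Conditions: OsO4 (2 mol %), NMO (1.5 equiv), acetone/H2O (4:1), rt
Reagents that add atoms: osmium tetroxide (catalytic oxygen carrier), O=[Os](=O)(=O)=O; N-methylmorpholine N-oxide, C[N+]1([O-])CCOCC1; water, O
Why: In this Upjohn dihydroxylation OsO4 adds by a concerted syn [3+2] process to the more electron-rich, unhalogenated C1=C6 bond from the β face opposite the acetonide, which sets C6 and C1 cis to each other and trans to C5–O, while the bromine-bearing C2=C3 bond is deactivated and stays.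

Step 4
Reactants: 4 (3aS,4R,5R,7aS)-7-bromo-2,2-dimethyl-3a,4,5,7a-tetrahydro-1,3-benzodioxole-4,5-diol
Product: 6 (3aS,4R,5R,7aS)-7-bromo-4-[(4-methoxyphenyl)methoxy]-2,2-dimethyl-3a,4,5,7a-tetrahydro-1,3-benzodioxol-5-ol, via dibutylstannylene acetal 5 (not isolated)
Conditions: Bu2SnO (1.1 equiv), PhMe, reflux, Dean–Stark; then PMBBr (1.2 equiv), Bu4NBr (0.2 equiv), 80 °C
Reagents that add atoms: 4-methoxybenzyl bromide, COc1ccc(CBr)cc1; dibutyltin oxide (its atoms stay in 5 only), CCCC[Sn](=O)CCCC
Why: This is a stannylene-acetal-mediated regioselective mono-O-alkylation of a cis-1,2-diol, in which the half-chair that keeps O4 pseudoaxial away from the bromine (allylic 1,2-strain) has O6 equatorial and O1 pseudoaxial, and the tin acetal activates the equatorial, more acidic O6 so that the PMB group should be placed there.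

Step 5
Reactants: 6 (3aS,4R,5R,7aS)-7-bromo-4-[(4-methoxyphenyl)methoxy]-2,2-dimethyl-3a,4,5,7a-tetrahydro-1,3-benzodioxol-5-ol
Product: 7 (3aS,4R,5R,7aS)-7-bromo-5-methoxy-4-[(4-methoxyphenyl)methoxy]-2,2-dimethyl-3a,4,5,7a-tetrahydro-1,3-benzodioxole
Conditions: NaH (1.3 equiv), MeI (2 equiv), THF, 0 °C to rt
Reagents that add atoms: iodomethane, CI
Why: Williamson etherification of the remaining allylic alkoxide at O1 with iodomethane touches no stereocentre, and the acetonide, the PMB ether and the alkenyl bromide are inert to NaH.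

Step 6
Reactants: 7 (3aS,4R,5R,7aS)-7-bromo-5-methoxy-4-[(4-methoxyphenyl)methoxy]-2,2-dimethyl-3a,4,5,7a-tetrahydro-1,3-benzodioxole; 8 (tributylstannyl)methanol
Product: 9 [(3aR,6R,7R,7aR)-6-methoxy-7-[(4-methoxyphenyl)methoxy]-2,2-dimethyl-3a,6,7,7a-tetrahydro-1,3-benzodioxol-4-yl]methanol
Conditions: Pd(PPh3)4 (10 mol %), 1,4-dioxane, 100 °C
Reagents that add atoms: (tributylstannyl)methanol 8, OC[Sn](CCCC)(CCCC)CCCC
Why: In this Kosugi–Migita–Stille hydroxymethylation the alkenyl C3–Br bond adds oxidatively to zerovalent palladium, the α-oxygenated CH2OH group is transferred from tin in preference to butyl, and reductive elimination forms C3–C7 without the alcohol needing protection.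

Step 7
Reactants: 9 [(3aR,6R,7R,7aR)-6-methoxy-7-[(4-methoxyphenyl)methoxy]-2,2-dimethyl-3a,6,7,7a-tetrahydro-1,3-benzodioxol-4-yl]methanol; 10 benzoyl chloride
Product: 11 [(3aR,6R,7R,7aR)-6-methoxy-7-[(4-methoxyphenyl)methoxy]-2,2-dimethyl-3a,6,7,7a-tetrahydro-1,3-benzodioxol-4-yl]methyl benzoate
Conditions: BzCl (1.2 equiv), Et3N, DMAP (cat.), CH2Cl2, 0 °C
Reagents that add atoms: benzoyl chloride 10, O=C(Cl)c1ccccc1
Why: DMAP-catalysed acylation of the only free hydroxyl, the primary allylic O7–H, by benzoyl chloride is a routine esterification.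

Step 8
Reactants: 11 [(3aR,6R,7R,7aR)-6-methoxy-7-[(4-methoxyphenyl)methoxy]-2,2-dimethyl-3a,6,7,7a-tetrahydro-1,3-benzodioxol-4-yl]methyl benzoate
Product: 12 [(3R,4S,5R,6R)-5,6-dihydroxy-3-methoxy-4-[(4-methoxyphenyl)methoxy]cyclohex-1-en-1-yl]methyl benzoate (O4–H and O5–H free)
Conditions: AcOH/H2O (4:1), 60 °C
Reagents that add atoms: none
Why: Acid-catalysed acetal hydrolysis in warm aqueous acetic acid opens the cis-fused dioxolane and frees O4–H and O5–H, while the PMB ether, the methyl ether and the benzoate, which need stronger acid, an oxidant or base, stay in place.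

Step 9
Reactants: 12 [(3R,4S,5R,6R)-5,6-dihydroxy-3-methoxy-4-[(4-methoxyphenyl)methoxy]cyclohex-1-en-1-yl]methyl benzoate; 10 benzoyl chloride
Product: 13 [(3R,4R,5R,6R)-5-benzoyloxy-6-hydroxy-3-methoxy-4-[(4-methoxyphenyl)methoxy]cyclohex-1-en-1-yl]methyl benzoate (O5 benzoate, O4–H free)
Conditions: BzCl (1.1 equiv), Me2SnCl2 (5 mol %), i-Pr2NEt (1.5 equiv), THF, rt
Reagents that add atoms: benzoyl chloride 10, O=C(Cl)c1ccccc1
Why: This is a Me2SnCl2-catalysed regioselective monobenzoylation of a cis-1,2-diol, in which the tin chelate of O4/O5 is acylated at the equatorial O5 while O4 is pseudoaxial next to the C3 branch (allylic 1,2-strain), the same preference for the equatorial hydroxyl that axial/equatorial cis-diols of pyranosides show, and the mild amine base should limit benzoyl migration.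

Step 10
Reactants: 13 [(3R,4R,5R,6R)-5-benzoyloxy-6-hydroxy-3-methoxy-4-[(4-methoxyphenyl)methoxy]cyclohex-1-en-1-yl]methyl benzoate
Product: 14 [(3R,4R,5R,6R)-5-benzoyloxy-4,6-dihydroxy-3-methoxycyclohex-1-en-1-yl]methyl benzoate (CNP0349013.4)
Conditions: DDQ (1.3 equiv), CH2Cl2/pH 7 phosphate buffer (10:1), 0 °C to rt
Reagents that add atoms: none
Why: Oxidative PMB ether cleavage by DDQ (hydride abstraction to the oxocarbenium ion, then hydrolysis) releases O6–H under neutral conditions that should neither hydrolyse nor shift the benzoates and that leave the alkene and the methyl ether alone.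

**Compound list**

1 | bromobenzene | Brc1ccccc1 | starting material
2 | (1S,2S)-3-bromocyclohexa-3,5-diene-1,2-diol | C1=C(Br)[C@@H](O)[C@@H](O)C=C1 | intermediate
3 | (3aS,7aS)-4-bromo-2,2-dimethyl-3a,7a-dihydro-1,3-benzodioxole | C1=C(Br)[C@H]2OC(C)(C)O[C@H]2C=C1 | intermediate
4 | (3aS,4R,5R,7aS)-7-bromo-2,2-dimethyl-3a,4,5,7a-tetrahydro-1,3-benzodioxole-4,5-diol | O[C@@H]1C=C(Br)[C@H]2OC(C)(C)O[C@H]2[C@@H]1O | intermediate
5 | dibutylstannylene acetal of 4 (2,2-dibutyl-1,3,2-dioxastannolane across O1 and O6, drawn as the monomer) | CCCC[Sn]1(CCCC)O[C@@H]2C=C(Br)[C@H]3OC(C)(C)O[C@H]3[C@@H]2O1 | intermediate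
6 | (3aS,4R,5R,7aS)-7-bromo-4-[(4-methoxyphenyl)methoxy]-2,2-dimethyl-3a,4,5,7a-tetrahydro-1,3-benzodioxol-5-ol | O[C@@H]1C=C(Br)[C@H]2OC(C)(C)O[C@H]2[C@@H]1OCc3ccc(OC)cc3 | intermediate
7 | (3aS,4R,5R,7aS)-7-bromo-5-methoxy-4-[(4-methoxyphenyl)methoxy]-2,2-dimethyl-3a,4,5,7a-tetrahydro-1,3-benzodioxole | CO[C@@H]1C=C(Br)[C@H]2OC(C)(C)O[C@H]2[C@@H]1OCc3ccc(OC)cc3 | intermediate
8 | (tributylstannyl)methanol | OC[Sn](CCCC)(CCCC)CCCC | starting material
9 | [(3aR,6R,7R,7aR)-6-methoxy-7-[(4-methoxyphenyl)methoxy]-2,2-dimethyl-3a,6,7,7a-tetrahydro-1,3-benzodioxol-4-yl]methanol | CO[C@@H]1C=C(CO)[C@H]2OC(C)(C)O[C@H]2[C@@H]1OCc3ccc(OC)cc3 | intermediate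
10 | benzoyl chloride | O=C(Cl)c1ccccc1 | starting material
11 | [(3aR,6R,7R,7aR)-6-methoxy-7-[(4-methoxyphenyl)methoxy]-2,2-dimethyl-3a,6,7,7a-tetrahydro-1,3-benzodioxol-4-yl]methyl benzoate | CO[C@@H]1C=C(COC(=O)c3ccccc3)[C@H]2OC(C)(C)O[C@H]2[C@@H]1OCc4ccc(OC)cc4 | intermediate
12 | [(3R,4S,5R,6R)-5,6-dihydroxy-3-methoxy-4-[(4-methoxyphenyl)methoxy]cyclohex-1-en-1-yl]methyl benzoate | CO[C@@H]1C=C(COC(=O)c2ccccc2)[C@@H](O)[C@@H](O)[C@@H]1OCc3ccc(OC)cc3 | intermediate
13 | [(3R,4R,5R,6R)-5-benzoyloxy-6-hydroxy-3-methoxy-4-[(4-methoxyphenyl)methoxy]cyclohex-1-en-1-yl]methyl benzoate | CO[C@@H]1C=C(COC(=O)c2ccccc2)[C@@H](O)[C@@H](OC(=O)c2ccccc2)[C@@H]1OCc3ccc(OC)cc3 | intermediate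
14 | [(3R,4R,5R,6R)-5-benzoyloxy-4,6-dihydroxy-3-methoxycyclohex-1-en-1-yl]methyl benzoate | CO[C@@H]1C=C(COC(=O)c2ccccc2)[C@@H](O)[C@@H](OC(=O)c2ccccc2)[C@@H]1O | target

**Count and risks**

Total step count: 10. Longest linear sequence: 10 steps (1 to 14); 8 and 10 are purchased.

Step 4 – loss of site selectivity in the tin-mediated alkylation. The stannylene acetal may open at the pseudoaxial allylic O1 or be alkylated twice, so that the PMB group ends on the wrong oxygen. The fallback replaces tin control by steric control and sets out from 4. TBSCl and imidazole in DMF at 0 °C should silylate the less hindered allylic O1–H (O6–H is flanked by two oxygenated carbons) to give the O1 silyl ether F1. 4-Methoxybenzyl 2,2,2-trichloroacetimidate with Sc(OTf)3 (cat.) in toluene at 0 °C, an acid-catalysed etherification that avoids base-induced silyl migration, would then give the O1-TBS O6-PMB diether F2. Bu4NF in THF frees O1–H and the route is rejoined at 6.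

Step 9 – acylation at the wrong hydroxyl or acyl scrambling. The allylic O4 may be benzoylated, both hydroxyls may react, or a benzoyl group may migrate between O5, O4 and O7. The fallback locks O4 and O7 in a temporary ring instead of relying on kinetic selection and sets out from 9. Aqueous AcOH (4:1) at 60 °C removes the acetonide to give the O4,O5,O7-triol F3. PhCH(OMe)2 with CSA (cat.) in MeCN under equilibrating conditions should favour the six-membered benzylidene acetal across O7 and O4, as in the 4,6-O-benzylidenation of galactopyranosides that also carry a cis-diol, giving the 4,7-O-benzylidene acetal F4 with only O5–H free. BzCl in pyridine gives the O5 benzoate F5, and aqueous AcOH at 50 °C cleaves the acetal to the O4,O7-diol F6. BzCl (1.05 equiv) with 2,4,6-collidine in CH2Cl2 at −40 °C benzoylates the primary O7–H selectively and the route is rejoined at 13.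

Step 6 – sluggish cross-coupling. Transmetallation at the hindered alkenyl bromide next to the acetonide oxygen may be slow, allowing butyl transfer, protodebromination or catalyst decay to compete. The fallback brings in C7 as carbon monoxide and sets out from 7. CO (1 atm), MeOH, Et3N, Pd(OAc)2 and 1,3-bis(diphenylphosphino)propane in DMF at 70 °C (Heck-type alkoxycarbonylation of the alkenyl bromide) should give the methyl cyclohexenecarboxylate F7. 1,2-Reduction of the enoate with i-Bu2AlH in CH2Cl2 at −78 °C gives the allylic alcohol and the route is rejoined at 9.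

**Further compounds**

F1 | step 4 | O1-(tert-butyldimethylsilyl) ether of diol 4 (O6–H free, stereocentres as in 4) | CC(C)(C)[Si](C)(C)O[C@@H]1C=C(Br)[C@H]2OC(C)(C)O[C@H]2[C@@H]1O
F2 | step 4 | O1-(tert-butyldimethylsilyl) O6-(4-methoxybenzyl) diether of diol 4 | CC(C)(C)[Si](C)(C)O[C@@H]1C=C(Br)[C@H]2OC(C)(C)O[C@H]2[C@@H]1OCc3ccc(OC)cc3
F3 | step 9 | O4,O5,O7-triol: 9 without the acetonide (O1-methyl, O6-PMB) | CO[C@@H]1C=C(CO)[C@@H](O)[C@@H](O)[C@@H]1OCc3ccc(OC)cc3
F4 | step 9 | 4,7-O-benzylidene acetal of F3 (six-membered ring across O4 and O7, phenyl equatorial, acetal H syn to H4, O5–H free) | CO[C@@H]1C=C2CO[C@@H](c3ccccc3)O[C@H]2[C@@H](O)[C@@H]1OCc4ccc(OC)cc4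
F5 | step 9 | O5 benzoate of F4 | CO[C@@H]1C=C2CO[C@@H](c3ccccc3)O[C@H]2[C@@H](OC(=O)c3ccccc3)[C@@H]1OCc4ccc(OC)cc4
F6 | step 9 | O4,O7-diol with O5 benzoate, O6-PMB and O1-methyl | CO[C@@H]1C=C(CO)[C@@H](O)[C@@H](OC(=O)c2ccccc2)[C@@H]1OCc3ccc(OC)cc3
F7 | step 6 | methyl ester at C3 in place of bromine in 7 (methyl cyclohexenecarboxylate, stereocentres as in 7) | CO[C@@H]1C=C(C(=O)OC)[C@H]2OC(C)(C)O[C@H]2[C@@H]1OCc3ccc(OC)cc3
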